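Ring A is made last, by disconnecting its C8–C8a bond. Ring A carries four contiguous oxygens (C5–C8) in which C5-OMe and the free C8-OH are para, and this is the pattern that thermolysis of a squarate-derived 4-alkenyl-2,3,4-trimethoxycyclobutenone delivers. In one operation the four-membered ring opens to a dienylketene, closes onto the pyranone C4a=C8a alkene and aromatises, forming ring A with all four oxygens correctly differentiated. The precursor is the (S)-2-(3,4-dimethoxyphenyl)-2,3-dihydropyran-4-one bearing that cyclobutenone on its α-carbon (future C4a). C2 is set earlier by an asymmetric hetero-Diels–Alder reaction.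

Key step: step 8

Remark on numbering: atoms that end up in the chromanone are called by flavanone locants (C2, C3, C4, C4a, C5–C8, C8a); systematic names use pyran locants.

Remark on design: the C4 carbonyl of the pyranone is a vinylogous ester, so acid and a diol would add at C8a or open the ring instead of giving a ketal, and such a ketal would be a labile vinylogous orthoester. C4 is therefore carried through the organolithium step as a silyl-protected carbinol and returned to the ketone before the thermolysis, which then gives the target itself and spares the electron-rich C8 phenol any later oxidant or base.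

Assumption: the (S)-BINOL/Ti(OiPr)4 catalyst is taken to direct the diene to the Si face of the aldehyde and so to the (S)-pyranone, as its sense of induction in related aldehyde additions suggests; should the sense be opposite, (R)-BINOL is used.

Remark on spectator centres: the C4 carbinol configuration and the cyclobutenone carbinol carbon (formed as both epimers, left undefined in the SMILES) are both erased before or in the key step.

Step 1
Reactants: 1 3,4-dimethoxybenzaldehyde; 2 (E)-1-methoxy-3-(trimethylsilyloxy)buta-1,3-diene
Product: 4 (2S)-2-(3,4-dimethoxyphenyl)-2,3-dihydro-4H-pyran-4-one, via silyl aldol adduct 3 (not isolated)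
Conditions: (S)-BINOL (20 mol %), Ti(OiPr)4 (10 mol %), 4 Å MS, Et2O, –20 °C; then CF3CO2H, CH2Cl2, 0 °C
Reagents that add atoms: none
Why: Titanium–BINOL-catalysed hetero-Diels–Alder reaction of an aryl aldehyde with Danishefsky's diene (Keck conditions, Mukaiyama aldol then acid-induced ring closure with loss of methanol) is established chemistry, and the chiral Lewis acid shields one face of the bound aldehyde so that C–C bond formation on the Si face sets C2 as S.

Step 2
Reactants: 4 (2S)-2-(3,4-dimethoxyphenyl)-2,3-dihydro-4H-pyran-4-one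
Product: 5 (2S)-2-(3,4-dimethoxyphenyl)-5-iodo-2,3-dihydro-4H-pyran-4-one
Conditions: I2, pyridine, CH2Cl2, 0 °C to rt
Reagents that add atoms: iodine, II
Why: Johnson-type α-iodination of a cyclic enone, here helped by the enol-ether character of the α-carbon of the vinylogous ester, should iodinate only that carbon, since I2/pyridine does not attack the dimethoxyphenyl ring and the mild base leaves C2 alone.

Step 3
Reactants: 5 (2S)-2-(3,4-dimethoxyphenyl)-5-iodo-2,3-dihydro-4H-pyran-4-one
Product: 6 (2S,4S)-2-(3,4-dimethoxyphenyl)-5-iodo-3,4-dihydro-2H-pyran-4-ol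
Conditions: NaBH4, CeCl3·7H2O, MeOH, –78 to –20 °C
Reagents that add atoms: none
Why: Luche reduction should give clean 1,2-reduction of the α-iodo enone, with axial hydride delivery onto the half-chair that holds the aryl group equatorial expected to favour the 2,4-cis alcohol (substrate control), a centre whose configuration is immaterial because C4 is reoxidised in step 7.

Step 4
Reactants: 6 (2S,4S)-2-(3,4-dimethoxyphenyl)-5-iodo-3,4-dihydro-2H-pyran-4-ol
Product: 7 (2S,4S)-2-(3,4-dimethoxyphenyl)-5-iodo-4-(triethylsilyloxy)-3,4-dihydro-2H-pyran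
Conditions: Et3SiCl, imidazole, CH2Cl2, 0 °C
Reagents that add atoms: chlorotriethylsilane, CC[Si](Cl)(CC)CC
Why: Imidazole-promoted silylation of a secondary allylic alcohol is routine and removes the acidic proton before lithiation, while the triethylsilyl ether is later cleaved by buffered fluoride.

Step 5
Reactants: 7 (2S,4S)-2-(3,4-dimethoxyphenyl)-5-iodo-4-(triethylsilyloxy)-3,4-dihydro-2H-pyran; 8 dimethyl squarate
Product: 11 4-[(2S,4S)-2-(3,4-dimethoxyphenyl)-4-(triethylsilyloxy)-3,4-dihydro-2H-pyran-5-yl]-2,3,4-trimethoxycyclobut-2-en-1-one, via vinyllithium 9 (not isolated), via lithium alkoxide 10 (not isolated)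
Conditions: t-BuLi (2.1 equiv), Et2O, –78 °C; cannulate into 8, THF, –78 °C; then MeOTf, –78 to 0 °C
Reagents that add atoms: methyl trifluoromethanesulfonate, COS(=O)(=O)C(F)(F)F
Why: Iodine–lithium exchange is far faster at –78 °C than any deprotonation of the substrate, the vinyllithium adds 1,2 to one carbonyl of the squarate ester as organolithiums generally do (inverse addition prevents double addition), and the tertiary lithium alkoxide is trapped by O-methylation with MeOTf, the new carbinol centre arising as both epimers, which serve equally.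

Step 6
Reactants: 11 4-[(2S,4S)-2-(3,4-dimethoxyphenyl)-4-(triethylsilyloxy)-3,4-dihydro-2H-pyran-5-yl]-2,3,4-trimethoxycyclobut-2-en-1-one
Product: 12 4-[(2S,4S)-2-(3,4-dimethoxyphenyl)-4-hydroxy-3,4-dihydro-2H-pyran-5-yl]-2,3,4-trimethoxycyclobut-2-en-1-one
Conditions: Bu4NF/AcOH, THF, 0 °C
Reagents that add atoms: none
Why: Fluoride-mediated desilylation buffered with acetic acid should cleave the labile triethylsilyl ether without leaving a free alkoxide beside the base-sensitive cyclobutenone and without acid strong enough to disturb the allylic enol ether.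

Step 7
Reactants: 12 4-[(2S,4S)-2-(3,4-dimethoxyphenyl)-4-hydroxy-3,4-dihydro-2H-pyran-5-yl]-2,3,4-trimethoxycyclobut-2-en-1-one
Product: 13 (2S)-2-(3,4-dimethoxyphenyl)-5-(1,2,3-trimethoxy-4-oxocyclobut-2-en-1-yl)-2,3-dihydro-4H-pyran-4-one
Conditions: Dess–Martin periodinane, pyridine, CH2Cl2, 0 °C to rt
Reagents that add atoms: none
Why: Dess–Martin oxidation of a hindered secondary allylic alcohol under pyridine buffer should restore the vinylogous ester carbonyl while leaving the cyclobutenone, the enol ether and C2 untouched.

Step 8
Reactants: 13 (2S)-2-(3,4-dimethoxyphenyl)-5-(1,2,3-trimethoxy-4-oxocyclobut-2-en-1-yl)-2,3-dihydro-4H-pyran-4-one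
Product: 16 (2S)-2-(3,4-dimethoxyphenyl)-8-hydroxy-5,6,7-trimethoxy-2,3-dihydro-4H-chromen-4-one, via dienylketene 14 (not isolated), via cyclohexadienone 15 (not isolated)
Conditions: toluene (0.01 M, degassed), 110 °C, Ar
Reagents that add atoms: none
Why: Heat opens the cyclobutenone by conrotatory 4π electrocyclic cleavage of its C(=O)–C(OMe) bond to dienylketene 14, and a disrotatory 6π electrocyclisation then joins the ketene carbon to C8a, forming the C8–C8a bond and closing the six-membered carbocyclic ring A; enolisation of cyclohexadienone 15 aromatises it. The closest known reaction type is the Moore rearrangement of 4-alkenyl- and 4-aryl-4-alkoxycyclobutenones from squarate esters to hydroquinone monoethers. Ring A is closed by thermal 6π electrocyclisation of the triene made up of the ketene C=C, the dimethoxy alkene and the C4a=C8a bond, and connectivity fixes the oxygen pattern: the methylated carbinol carbon becomes C5, the two squarate carbons C6 and C7, and the ketene carbon the free C8 phenol. No lasting stereocentre is formed, since the C8a centre of 15 is lost on tautomerisation, and the neutral thermal conditions should leave C2 untouched. The selectivity needed is torquoselective ring opening with the carbinol methoxy group turning outward and the pyranonyl group inward toward the ketene; the strong outward preference of an oxygen donor at that carbon secures it for either epimer of 13. High dilution under argon keeps the ketene from bimolecular capture.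

Compound list
1 | 3,4-dimethoxybenzaldehyde | COc1ccc(C=O)cc1OC | starting material
2 | (E)-1-methoxy-3-(trimethylsilyloxy)buta-1,3-diene | CO/C=C/C(=C)O[Si](C)(C)C | starting material
3 | (S,E)-5-(3,4-dimethoxyphenyl)-1-methoxy-5-(trimethylsilyloxy)pent-1-en-3-one | CO/C=C/C(=O)C[C@H](O[Si](C)(C)C)c1ccc(OC)c(OC)c1 | intermediate
4 | (2S)-2-(3,4-dimethoxyphenyl)-2,3-dihydro-4H-pyran-4-one | O=C1C[C@@H](c2ccc(OC)c(OC)c2)OC=C1 | intermediate
5 | (2S)-2-(3,4-dimethoxyphenyl)-5-iodo-2,3-dihydro-4H-pyran-4-one | O=C1C[C@@H](c2ccc(OC)c(OC)c2)OC=C1I | intermediate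
6 | (2S,4S)-2-(3,4-dimethoxyphenyl)-5-iodo-3,4-dihydro-2H-pyran-4-ol (2,4-cis) | O[C@H]1C[C@@H](c2ccc(OC)c(OC)c2)OC=C1I | intermediate
7 | (2S,4S)-2-(3,4-dimethoxyphenyl)-5-iodo-4-(triethylsilyloxy)-3,4-dihydro-2H-pyran | CC[Si](CC)(CC)O[C@H]1C[C@@H](c2ccc(OC)c(OC)c2)OC=C1I | intermediate
8 | dimethyl squarate (3,4-dimethoxycyclobut-3-ene-1,2-dione) | COC1=C(OC)C(=O)C1=O | starting material
9 | (2S,4S)-2-(3,4-dimethoxyphenyl)-5-lithio-4-(triethylsilyloxy)-3,4-dihydro-2H-pyran | CC[Si](CC)(CC)O[C@H]1C[C@@H](c2ccc(OC)c(OC)c2)OC=C1[Li] | intermediate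
10 | lithium 1-[(2S,4S)-2-(3,4-dimethoxyphenyl)-4-(triethylsilyloxy)-3,4-dihydro-2H-pyran-5-yl]-2,3-dimethoxy-4-oxocyclobut-2-en-1-olate (both epimers at the carbinol carbon) | CC[Si](CC)(CC)O[C@H]1C[C@@H](c2ccc(OC)c(OC)c2)OC=C1C3(O[Li])C(OC)=C(OC)C3=O | intermediate
11 | 4-[(2S,4S)-2-(3,4-dimethoxyphenyl)-4-(triethylsilyloxy)-3,4-dihydro-2H-pyran-5-yl]-2,3,4-trimethoxycyclobut-2-en-1-one (both epimers at the cyclobutenone C4) | CC[Si](CC)(CC)O[C@H]1C[C@@H](c2ccc(OC)c(OC)c2)OC=C1C3(OC)C(OC)=C(OC)C3=O | intermediate
12 | 4-[(2S,4S)-2-(3,4-dimethoxyphenyl)-4-hydroxy-3,4-dihydro-2H-pyran-5-yl]-2,3,4-trimethoxycyclobut-2-en-1-one (both epimers at the cyclobutenone C4) | O[C@H]1C[C@@H](c2ccc(OC)c(OC)c2)OC=C1C3(OC)C(OC)=C(OC)C3=O | intermediate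
13 | (2S)-2-(3,4-dimethoxyphenyl)-5-(1,2,3-trimethoxy-4-oxocyclobut-2-en-1-yl)-2,3-dihydro-4H-pyran-4-one (both epimers at the cyclobutenone carbinol carbon; key-step precursor) | O=C1C[C@@H](c2ccc(OC)c(OC)c2)OC=C1C3(OC)C(OC)=C(OC)C3=O | intermediate
14 | (2S)-2-(3,4-dimethoxyphenyl)-5-[(1Z)-1,2,3-trimethoxy-4-oxobuta-1,3-dien-1-yl]-2,3-dihydro-4H-pyran-4-one (dienylketene) | O=C=C(OC)/C(OC)=C(OC)\C1=CO[C@H](c2ccc(OC)c(OC)c2)CC1=O | intermediate
15 | (2S)-2-(3,4-dimethoxyphenyl)-5,6,7-trimethoxy-2,3-dihydro-4H-chromene-4,8(8aH)-dione (C8a transient, undefined) | O=C1C(OC)=C(OC)C(OC)=C2C(=O)C[C@@H](c3ccc(OC)c(OC)c3)OC12 | intermediate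
16 | (2S)-2-(3,4-dimethoxyphenyl)-8-hydroxy-5,6,7-trimethoxy-2,3-dihydro-4H-chromen-4-one | COc1ccc([C@@H]2CC(=O)c3c(c(O)c(OC)c(OC)c3OC)O2)cc1OC | target

Total step count: 8. Longest linear sequence: 8 steps (1 to 16); dimethyl squarate 8 enters at step 5.

Steps most likely to fail

Step 8. The dienylketene may be consumed by bimolecular pathways, or closure onto the push–pull C4a=C8a bond of the free pyranone may be slow enough for decomposition to compete. Prolonged heating could also erode C2 through reversible ring opening of the hydroxyflavanone. The fallback changes the order so that ring A is made at the alcohol oxidation level, where the alkene is a plain enol ether and the product cannot open to a chalcone. It sets out from 11. Thermolysis in toluene at 80–110 °C should give (2S,4S)-2-(3,4-dimethoxyphenyl)-5,6,7-trimethoxy-4-(triethylsilyloxy)-3,4-dihydro-2H-chromen-8-ol F1. Bu4NF/AcOH in THF should then give (2S,4S)-2-(3,4-dimethoxyphenyl)-5,6,7-trimethoxy-3,4-dihydro-2H-chromene-4,8-diol F2. Activated MnO2 in CH2Cl2, which is selective for benzylic carbinols, should oxidise C4 and bring the sequence back to the route at 16.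

Step 5. The hindered tertiary lithium alkoxide may be captured only slowly by MeOTf, so that on warming it decomposes or the reagent alkylates elsewhere; silyl migration from oxygen to the lithiated carbon is a second possible loss. The fallback separates C–C bond formation from O-alkylation. It sets out from 7: exchange and addition to 8 are run as before but quenched at –78 °C with aqueous NH4Cl, and 4-hydroxy-2,3-dimethoxy-4-[(2S,4S)-2-(3,4-dimethoxyphenyl)-4-(triethylsilyloxy)-3,4-dihydro-2H-pyran-5-yl]cyclobut-2-en-1-one F3 is isolated. Methylation of this neutral carbinol with MeI, Ag2O and K2CO3 in MeCN (Purdie conditions, the standard treatment of squarate adducts) comes back to the route at 11.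

Step 6. Once set free, the C4 hydroxyl sits next to the cyclobutenone and may add to its carbonyl or displace the vinylogous-ester methoxy group under the basicity of fluoride, and the allylic enol ether may transpose if the medium turns acidic. The fallback merges unmasking and oxidation so that the alcohol never accumulates. It sets out from 11: IBX in DMSO at room temperature, which is known to convert triethylsilyl ethers directly into carbonyl compounds under non-basic conditions, should give the ketone in one operation, bypassing 12 and coming back to the route at 13. This fallback makes no new compound (F0).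

Further compounds
F1 | step 8 | (2S,4S)-2-(3,4-dimethoxyphenyl)-5,6,7-trimethoxy-4-(triethylsilyloxy)-3,4-dihydro-2H-chromen-8-ol | CC[Si](CC)(CC)O[C@H]1C[C@@H](c2ccc(OC)c(OC)c2)Oc2c(O)c(OC)c(OC)c(OC)c21
F2 | step 8 | (2S,4S)-2-(3,4-dimethoxyphenyl)-5,6,7-trimethoxy-3,4-dihydro-2H-chromene-4,8-diol | O[C@H]1C[C@@H](c2ccc(OC)c(OC)c2)Oc2c(O)c(OC)c(OC)c(OC)c21
F3 | step 5 | 4-hydroxy-2,3-dimethoxy-4-[(2S,4S)-2-(3,4-dimethoxyphenyl)-4-(triethylsilyloxy)-3,4-dihydro-2H-pyran-5-yl]cyclobut-2-en-1-one | CC[Si](CC)(CC)O[C@H]1C[C@@H](c2ccc(OC)c(OC)c2)OC=C1C3(O)C(OC)=C(OC)C3=O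
F0 | step 6 | none | none
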